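If amber and grey are to be compared on final product, the meeting agreed, the count is best kept as the fraction of the substrate charge still left.

| flask | substrate | free catalyst | remark | time |
|---|---|---|---|---|
| Monday's | 2.3 M | 1.9 mM | run made earlier |  |
| Sunday's | 2.3 M | 3.7 mM | run made earlier |  |
| Saturday's | 2.3 M | 5.1 mM | run made earlier |  |
| Thursday's | 1.6 M | 2.3 mM | run made earlier |  |
| amber | 2.3 M | 2.3 mM |  | 3.0 d |
| grey | 0.60 M | 6.0 mM |  | 2.0 d |

| run | time / h | product / % | substrate / % |
|---|---|---|---|
| Monday's | 6.00 | 5.1 | 92.9 |
| Monday's | 20.0 | 19.9 | 81.7 |
| Monday's | 30.0 | 27.2 | 73.5 |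
| Monday's | 48.0 | 42.4 | 58.4 |
| Sunday's | 6.00 | 10.4 | 89.9 |
| Sunday's | 20.0 | 34.1 | 65.5 |
| Sunday's | 30.0 | 48.4 | 49.8 |
| Sunday's | 48.0 | 72.2 | 26.8 |
| Saturday's | 6.00 | 14.8 | 85.1 |
| Saturday's | 20.0 | 44.6 | 55.7 |
| Saturday's | 30.0 | 62.4 | 37.4 |
| Saturday's | 48.0 | 87.8 | 13.0 |
| Thursday's | 4.00 | 6.4 | 93.5 |
| Thursday's | 10.0 | 15.2 | 84.3 |
| Thursday's | 20.0 | 30.4 | 69.4 |
| Thursday's | 48.0 | 64.4 | 38.3 |

(each reading ± 1 percentage point)

- the analysis behind the earlier runs scatters by 1 percentage point, standard deviation
- a reading or a percentage of product counts all its forms, free or not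

- the flask that ends with the higher amount of product, in percent of the substrate charged, or "neither" when 2 percentage points or less lies between them (amber / grey / neither)
- final product, as a percentage of the substrate charged, in amber
- final product, as a percentage of the substrate charged, in grey

I reported from Saturday's run, which goes furthest. Its readings at 20.0 h and 48.0 h give a half-speed level of 0.699 M (the apparent Michaelis constant) and a top rate of 14.0 h⁻¹ per catalyst, both readings carrying the scatter of the analysis.

For amber I proposed 1.01 as the reach, meaning top rate times catalyst times time, divided by the substrate charged. I proposed 0.304 as its tail price, the half-speed level as a fraction of the charge. My rule was that the fraction made, plus the tail price times the natural log of the inverse of the fraction left, equals the reach.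

A colleague objected that one run is thin. At Sunday's last reading the reach is 1.08, while the readings pay 1.13, so I conceded that Sunday's run stands a little ahead of the rule.

Correcting once from Saturday's 37.4% left, I put amber at 32.8% left, so 67.2% product. Grey has a reach of 6.72 and a tail price of 1.16. Once about 1 is paid for the fraction made, each halving of what is left in grey costs 0.804, which buys 7.11 halvings and leaves 0.737%. The meeting minuted grey, 32 percentage points ahead of amber, against a margin of 2 points.

The forecast, a little apart from my figures, gave 68% for amber and 98% for grey, so grey, noting that “Monday, Sunday and Saturday roughly collapse on catalyst × time”. The flasks give 69.6% for amber and 99.5% for grey, so grey, against my 67.2% and 99.3%.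

    crystals ⇌ product, rate k1*(cs1 - [product]) while solid is left; crystals form when [product] > cs1 (solubility = 0.260 M, k = 0.110 h⁻¹)
    catalyst intermediate B ⇌ free catalyst + product (K = 0.900 M, k = 33.0 h⁻¹)
    substrate + free catalyst → catalyst intermediate A (k = 59.0 M⁻¹ h⁻¹)
    catalyst intermediate A ⇌ catalyst intermediate B (K = 0.660, k = 2800 h⁻¹)

Grey read at 20 h has a reach of 2.80, against 1.01 for amber, and with the tail price of 1.16 the rule leaves 17.8% of the charge. That flask holds 8.57% substrate, about half of the reckoned fraction. Its product reads 90.9%, of which 27.9% of the charge is crystals.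

The earlier runs and the new flask are calculated for substances that don't exist.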